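**Retrosynthetic overview**

1. Target 13 comes from its 7,4'-bis(allyl ether) 12 by neutral deallylation; all three stereocentres are already present in 12.
2. Ring C of 12 is closed last, through the O1–C2 bond, from the acyclic epoxy alcohol 9, in which O1 is masked as a 1,1-dimethylallyl ether. One thermal operation should shift the five prenyl carbons from O1 to C8 ([3,3]) and let the freed O1 open the epoxide at C2.
3. Enabling feature: on ring A the prenyl-bearing C8 is the only free ortho position of the O1-bearing C8a (the other, C4a, carries C4), so a temporary O1–C bond can store the prenyl group. In ring C, C2 is benzylic to the para-oxygenated ring B and trans to the C3 oxygen, which is the imprint of a backside epoxide opening.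
4. 9 is traced to chalcone 7: Juliá–Colonna epoxidation sets C2 and C3, and chelation-controlled reduction sets C4. 7 comes from acetophenone 5 and aldehyde 6 (Claisen–Schmidt), and 5 from commercial 1. Rings A and B are bought; ring C is the only ring made.

Key step: step 7

Remark: poly-L-leucine is assumed to show with chalcone 7 the facial preference it shows with simple (E)-chalcones, which leads to the (2R,3S)-epoxy ketone; if the substrate deviated, poly-D-leucine would be used.

**Step 1**
Reactants: 1 1-(2,4-dihydroxy-6-methoxyphenyl)ethan-1-one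
Product: 2 1-[2-hydroxy-6-methoxy-4-(prop-2-en-1-yloxy)phenyl]ethan-1-one
Conditions: allyl bromide (1.05 equiv), K2CO3 (1.1 equiv), acetone, reflux
Reagents that add atoms: allyl bromide, C=CCBr
Why: Williamson etherification should occur only at the 4-hydroxyl, because the 2-hydroxyl is held in a hydrogen bond to the acetyl oxygen and is much less nucleophilic under carbonate conditions.

**Step 2**
Reactants: 2 1-[2-hydroxy-6-methoxy-4-(prop-2-en-1-yloxy)phenyl]ethan-1-one; 3 3-chloro-3-methylbut-1-yne
Product: 4 1-[2-methoxy-6-(2-methylbut-3-yn-2-yloxy)-4-(prop-2-en-1-yloxy)phenyl]ethan-1-one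
Conditions: DBU (1.6 equiv), CuCl2·2H2O (1 mol%), MeCN, 0 °C to rt
Reagents that add atoms: none
Why: Copper-catalysed O-propargylation of a phenoxide with a tertiary propargylic chloride (through a copper acetylide that ionises to an allenylidene-type electrophile) is the standard way to aryl 1,1-dimethylpropargyl ethers, and DBU should free the chelated 2-hydroxyl as its phenoxide for attack at the tertiary carbon.

**Step 3**
Reactants: 4 1-[2-methoxy-6-(2-methylbut-3-yn-2-yloxy)-4-(prop-2-en-1-yloxy)phenyl]ethan-1-one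
Product: 5 1-[2-methoxy-6-(2-methylbut-3-en-2-yloxy)-4-(prop-2-en-1-yloxy)phenyl]ethan-1-one
Conditions: H2 (1 atm), Pd/CaCO3 poisoned with Pb(OAc)2 (Lindlar catalyst), quinoline, EtOAc, rt, stopped after one equivalent of H2; product kept below 40 °C
Reagents that add atoms: none
Why: Lindlar semihydrogenation should stop at the terminal alkene, because the alkyne binds the poisoned palladium surface far more strongly than the monosubstituted alkenes of the product and of the allyl ether, and the ketone is not reduced.

**Step 4**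
Reactants: 5 1-[2-methoxy-6-(2-methylbut-3-en-2-yloxy)-4-(prop-2-en-1-yloxy)phenyl]ethan-1-one; 6 4-(prop-2-en-1-yloxy)benzaldehyde
Product: 7 (E)-1-[2-methoxy-6-(2-methylbut-3-en-2-yloxy)-4-(prop-2-en-1-yloxy)phenyl]-3-[4-(prop-2-en-1-yloxy)phenyl]prop-2-en-1-one
Conditions: KOH (50% aq), EtOH, rt
Reagents that add atoms: none
Why: Claisen–Schmidt aldol condensation under hydroxide should give the conjugated (E)-enone under thermodynamic control, and with both ortho oxygens of ring A alkylated no flavanone or aurone can form.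

**Step 5**
Reactants: 7 (E)-1-[2-methoxy-6-(2-methylbut-3-en-2-yloxy)-4-(prop-2-en-1-yloxy)phenyl]-3-[4-(prop-2-en-1-yloxy)phenyl]prop-2-en-1-one
Product: 8 [2-methoxy-6-(2-methylbut-3-en-2-yloxy)-4-(prop-2-en-1-yloxy)phenyl]{(2R,3S)-3-[4-(prop-2-en-1-yloxy)phenyl]oxiran-2-yl}methanone
Conditions: poly-L-leucine, urea–H2O2, DBU, THF, rt
Reagents that add atoms: urea–hydrogen peroxide, NC(N)=O.OO
Why: Juliá–Colonna epoxidation, a Weitz–Scheffer addition of hydroperoxide inside the helical polypeptide, should oxidise only the electron-poor enone (the three isolated alkenes do not accept a nucleophilic oxidant) and set both epoxide carbons, the future C3 and C2, as (2R,3S) under catalyst control.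

**Step 6**
Reactants: 8 [2-methoxy-6-(2-methylbut-3-en-2-yloxy)-4-(prop-2-en-1-yloxy)phenyl]{(2R,3S)-3-[4-(prop-2-en-1-yloxy)phenyl]oxiran-2-yl}methanone
Product: 9 (S)-[2-methoxy-6-(2-methylbut-3-en-2-yloxy)-4-(prop-2-en-1-yloxy)phenyl]{(2S,3S)-3-[4-(prop-2-en-1-yloxy)phenyl]oxiran-2-yl}methanol
Conditions: Zn(BH4)2, Et2O, −20 °C; H2O quench; chromatography on Et3N-deactivated silica
Reagents that add atoms: none
Why: Chelation-controlled hydride reduction of an α,β-epoxy ketone: zinc bridges the carbonyl and epoxide oxygens and hydride enters past the small epoxide hydrogen, which should give the erythro (anti) epoxy alcohol and thereby the (S)-carbinol that becomes C4, cis to the C3 oxygen.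

**Step 7**
Reactants: 9 (S)-[2-methoxy-6-(2-methylbut-3-en-2-yloxy)-4-(prop-2-en-1-yloxy)phenyl]{(2S,3S)-3-[4-(prop-2-en-1-yloxy)phenyl]oxiran-2-yl}methanol
Product: 12 (2R,3S,4S)-5-methoxy-8-(3-methylbut-2-en-1-yl)-7-(prop-2-en-1-yloxy)-2-[4-(prop-2-en-1-yloxy)phenyl]-3,4-dihydro-2H-chromene-3,4-diol, via ortho-dienone 10 (not isolated), via prenylphenol 11 (not isolated)
Conditions: PhMe (degassed), 2,6-lutidine (0.2 equiv), 110 °C, sealed tube, base-washed glass
Reagents that add atoms: none
Why: Proposed new method: heating should trigger the [3,3] aromatic Claisen shift of the aryl 1,1-dimethylallyl ether, which can deliver the allyl terminus only to C8 (the sole free ortho position of O1), giving dienone 10 and, after enolisation, the 8-prenyl phenol 11 with O1 set free. The unmasked O1–H should then open the trans-epoxide at the benzylic carbon C2 in a 6-endo-tet closure of ring C, with the neighbouring C4 hydroxyl hydrogen-bonded to the epoxide oxygen as internal acid. The closest known reaction types are the thermal Claisen rearrangement of aryl 1,1-dimethylallyl ethers to ortho-prenylphenols and the 6-endo cyclisation of 2-(3-aryl-2,3-epoxypropyl)phenols to 2,3-trans-flavan-3-ols; their coupling in one flask on an epoxy alcohol is the new element. C2 is set by stereospecific backside attack (inversion of the (S)-epoxide carbon to 2R, hence 2,3-trans), while C3 and C4 are carried over unchanged from 9. The step needs 6-endo over 5-exo closure, which the para-allyloxyphenyl group (weakening the C2–O bond) and the electron-withdrawing carbinol next to C3 should secure, and it needs the sigmatropic shift to outrun acid-induced epoxide rearrangement, which the lutidine-buffered non-polar medium should secure.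

**Step 8**
Reactants: 12 (2R,3S,4S)-5-methoxy-8-(3-methylbut-2-en-1-yl)-7-(prop-2-en-1-yloxy)-2-[4-(prop-2-en-1-yloxy)phenyl]-3,4-dihydro-2H-chromene-3,4-diol
Product: 13 (2R,3S,4S)-2-(4-hydroxyphenyl)-5-methoxy-8-(3-methylbut-2-en-1-yl)-3,4-dihydro-2H-chromene-3,4,7-triol
Conditions: Pd(PPh3)4 (5 mol%), morpholine (10 equiv), THF (degassed), rt; purification on Sephadex LH-20 (MeOH)
Reagents that add atoms: none
Why: Tsuji–Trost deallylation: zerovalent palladium ionises the two aryl allyl ethers and morpholine captures the allyl units irreversibly, under near-neutral conditions that should spare the prenyl group, the acid-labile benzylic C4 alcohol and the base-sensitive C2 centre.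

**Compound list**

1 | 1-(2,4-dihydroxy-6-methoxyphenyl)ethan-1-one | CC(=O)c1c(O)cc(O)cc1OC | starting material
2 | 1-[2-hydroxy-6-methoxy-4-(prop-2-en-1-yloxy)phenyl]ethan-1-one | CC(=O)c1c(O)cc(OCC=C)cc1OC | intermediate
3 | 3-chloro-3-methylbut-1-yne | C#CC(C)(C)Cl | starting material
4 | 1-[2-methoxy-6-(2-methylbut-3-yn-2-yloxy)-4-(prop-2-en-1-yloxy)phenyl]ethan-1-one | CC(=O)c1c(OC(C)(C)C#C)cc(OCC=C)cc1OC | intermediate
5 | 1-[2-methoxy-6-(2-methylbut-3-en-2-yloxy)-4-(prop-2-en-1-yloxy)phenyl]ethan-1-one | CC(=O)c1c(OC(C)(C)C=C)cc(OCC=C)cc1OC | intermediate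
6 | 4-(prop-2-en-1-yloxy)benzaldehyde | O=Cc1ccc(OCC=C)cc1 | starting material
7 | (E)-1-[2-methoxy-6-(2-methylbut-3-en-2-yloxy)-4-(prop-2-en-1-yloxy)phenyl]-3-[4-(prop-2-en-1-yloxy)phenyl]prop-2-en-1-one | COc1cc(OCC=C)cc(OC(C)(C)C=C)c1C(=O)/C=C/c1ccc(OCC=C)cc1 | intermediate
8 | [2-methoxy-6-(2-methylbut-3-en-2-yloxy)-4-(prop-2-en-1-yloxy)phenyl]{(2R,3S)-3-[4-(prop-2-en-1-yloxy)phenyl]oxiran-2-yl}methanone | COc1cc(OCC=C)cc(OC(C)(C)C=C)c1C(=O)[C@@H]2O[C@H]2c1ccc(OCC=C)cc1 | intermediate
9 | (S)-[2-methoxy-6-(2-methylbut-3-en-2-yloxy)-4-(prop-2-en-1-yloxy)phenyl]{(2S,3S)-3-[4-(prop-2-en-1-yloxy)phenyl]oxiran-2-yl}methanol | COc1cc(OCC=C)cc(OC(C)(C)C=C)c1[C@H](O)[C@@H]2O[C@H]2c1ccc(OCC=C)cc1 | intermediate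
10 | ortho-dienone from the [3,3] shift: 2-{(S)-hydroxy[(2S,3S)-3-(4-(prop-2-en-1-yloxy)phenyl)oxiran-2-yl]methyl}-3-methoxy-6-(3-methylbut-2-en-1-yl)-5-(prop-2-en-1-yloxy)cyclohexa-2,4-dien-1-one (either configuration at the sp3 ring carbon) | COC1=C([C@H](O)[C@@H]2O[C@H]2c2ccc(OCC=C)cc2)C(=O)C(CC=C(C)C)C(OCC=C)=C1 | intermediate
11 | 2-{(S)-hydroxy[(2S,3S)-3-(4-(prop-2-en-1-yloxy)phenyl)oxiran-2-yl]methyl}-3-methoxy-6-(3-methylbut-2-en-1-yl)-5-(prop-2-en-1-yloxy)phenol | COc1cc(OCC=C)c(CC=C(C)C)c(O)c1[C@H](O)[C@@H]2O[C@H]2c1ccc(OCC=C)cc1 | intermediate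
12 | (2R,3S,4S)-5-methoxy-8-(3-methylbut-2-en-1-yl)-7-(prop-2-en-1-yloxy)-2-[4-(prop-2-en-1-yloxy)phenyl]-3,4-dihydro-2H-chromene-3,4-diol | COc1cc(OCC=C)c(CC=C(C)C)c2c1[C@H](O)[C@H](O)[C@@H](c1ccc(OCC=C)cc1)O2 | intermediate
13 | (2R,3S,4S)-2-(4-hydroxyphenyl)-5-methoxy-8-(3-methylbut-2-en-1-yl)-3,4-dihydro-2H-chromene-3,4,7-triol (5-O-methyl-8-prenylafzelechin-4beta-ol) | COc1cc(O)c(CC=C(C)C)c2c1[C@H](O)[C@H](O)[C@@H](c1ccc(O)cc1)O2 | target

**Step count and risks**

Total step count: 8. Longest linear sequence: 8 steps (1 to 13); aldehyde 6 and chloroalkyne 3 are bought.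

Steps most likely to fail:

Step 7. The ring closure may take the 5-exo course at the inner epoxide carbon. The transient ortho-hydroxybenzyl alcohol may lose water to a quinone methide. The epoxide may ionise at C2 before O1 is free, which would rearrange it or leak stereochemistry. Fallback, from 9 and back to 12, with the two events separated and the benzylic oxygen covered:
- 9 would be silylated (Et3SiCl, imidazole, CH2Cl2, 0 °C) to the C4 triethylsilyl ether F1.
- F1 would be heated alone (PhMe, 2,6-lutidine, 100 °C) so that only the Claisen rearrangement takes place, and the 8-prenyl phenol F2 would be isolated.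
- F2 would be closed in a separate, known operation, the acid-catalysed 6-endo opening of aryl epoxides by an ortho-tethered phenol used for 2,3-trans-flavan-3-ols (pyridinium p-toluenesulfonate, CH2Cl2, −20 °C), to the 4-O-triethylsilyl flavan F3.
- Buffered desilylation (Bu4NF, AcOH, THF, 0 °C) would then rejoin the route at 12.

Step 5. Hydroperoxide addition to the twisted, electron-rich enone may be slow, and the uncatalysed background reaction may erode the enantioselectivity. Fallback, from 7 and back to 9, replacing catalyst-controlled nucleophilic epoxidation by reagent-controlled electrophilic epoxidation: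
- Luche reduction (NaBH4, CeCl3·7H2O, MeOH, 0 °C) would give the racemic allylic alcohol F4.
- Sharpless kinetic resolution (Ti(OiPr)4, L-(+)-diisopropyl tartrate, t-BuOOH (0.6 equiv), 4 Å molecular sieves, CH2Cl2, −20 °C) should epoxidise the (R)-enantiomer selectively to the erythro epoxy alcohol 9, leaving the slow (S)-enantiomer to be separated.
- The isolated terminal alkenes are not touched by the titanium peroxide, and steps 5 and 6 are bypassed.

Step 2. O-alkylation of the hydrogen-bonded, hindered phenoxide may stay incomplete while the tertiary chloride is consumed by elimination. Fallback, from 2 and directly to 5, replacing propargylation and semihydrogenation by π-allyl chemistry: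
- Pd(PPh3)4-catalysed decarboxylative O-allylation with tert-butyl 2-methylbut-3-en-2-yl carbonate (THF, 0 °C) would be used; this is known to give aryl 1,1-dimethylallyl ethers by kinetic attack at the more substituted allyl terminus.
- At this temperature the allylic carbonate should ionise much faster than the aryl allyl ether of 2.
- Step 3 is skipped, and the fallback makes no compound outside the compound list (entry F0).

**Further compounds**

F1 | step 7 | triethyl{(S)-[2-methoxy-6-(2-methylbut-3-en-2-yloxy)-4-(prop-2-en-1-yloxy)phenyl][(2R,3S)-3-(4-(prop-2-en-1-yloxy)phenyl)oxiran-2-yl]methoxy}silane (C4 triethylsilyl ether of 9) | COc1cc(OCC=C)cc(OC(C)(C)C=C)c1[C@H](O[Si](CC)(CC)CC)[C@@H]2O[C@H]2c1ccc(OCC=C)cc1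
F2 | step 7 | 3-methoxy-6-(3-methylbut-2-en-1-yl)-5-(prop-2-en-1-yloxy)-2-{(S)-[(2R,3S)-3-(4-(prop-2-en-1-yloxy)phenyl)oxiran-2-yl](triethylsilyloxy)methyl}phenol | COc1cc(OCC=C)c(CC=C(C)C)c(O)c1[C@H](O[Si](CC)(CC)CC)[C@@H]2O[C@H]2c1ccc(OCC=C)cc1
F3 | step 7 | (2R,3R,4S)-5-methoxy-8-(3-methylbut-2-en-1-yl)-7-(prop-2-en-1-yloxy)-2-[4-(prop-2-en-1-yloxy)phenyl]-4-(triethylsilyloxy)-3,4-dihydro-2H-chromen-3-ol (4-O-triethylsilyl ether of 12) | COc1cc(OCC=C)c(CC=C(C)C)c2c1[C@H](O[Si](CC)(CC)CC)[C@H](O)[C@@H](c1ccc(OCC=C)cc1)O2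
F4 | step 5 | racemic (E)-1-[2-methoxy-6-(2-methylbut-3-en-2-yloxy)-4-(prop-2-en-1-yloxy)phenyl]-3-[4-(prop-2-en-1-yloxy)phenyl]prop-2-en-1-ol | COc1cc(OCC=C)cc(OC(C)(C)C=C)c1C(O)/C=C/c1ccc(OCC=C)cc1
F0 | step 2 | none | none
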